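**Retrosynthetic overview**

1. Feature: the five-membered ring of the indenone (C1, C2, C3, C3a, C7a) is a hidden 2-aroylbenzoate. Ring A carries C1 on C7a at the ester level and C3 on C3a as the ketone that also bears ring B. One further carbon, C2, closes the ring, and it is the benzylic carbon on C6' of ring C in the ring C–O–ring D diaryl ether.
2. Key disconnection: C1–C2 and C2=C3 are cut together, giving a ring A/B keto ester and a ring C/D benzylic phosphonate. This is the only ring the route forms, since rings A to D are bought as arenes.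
3. Keto ester: the C3–ring B bond comes from aryllithium addition to a ring A bromoaldehyde followed by oxidation, and C1 comes from palladium-catalysed methoxycarbonylation of the bromide.
4. Phosphonate: the ring C–O–ring D bond comes from a Smiles rearrangement of the ring D salicylate ester (a depside) of a ring C salicylaldehyde. The formyl group that activates this shift then becomes C2 (CHO, CH2OH, CH2Br, CH2P(O)(OEt)2).
5. End game: the five benzyl ethers are removed with BCl3 and pentamethylbenzene.

Key step: step 18

Assumption: the target has no stereocentre, and rotation about its aryl–indenone and aryl–oxygen bonds is taken as free. No stereocontrol is therefore planned, and the single carbinol centre made on the way is racemic and is oxidised away.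

**Route**

Step 1
Reactants: 1 2-bromo-4,6-dimethoxybenzaldehyde
Product: 2 2-bromo-6-hydroxy-4-methoxybenzaldehyde
Conditions: BCl3 (1.2 equiv), CH2Cl2, −78 to 0 °C; then H2O
Reagents that add atoms: none
Why: Chelation-controlled aryl methyl ether cleavage, in which boron bridges the aldehyde oxygen and the ortho methoxy oxygen so that only the C6 ether is lost and the para methoxy group stays.

Step 2
Reactants: 2 2-bromo-6-hydroxy-4-methoxybenzaldehyde
Product: 3 2-(benzyloxy)-6-bromo-4-methoxybenzaldehyde
Conditions: BnBr, K2CO3, DMF, rt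
Reagents that add atoms: benzyl bromide, BrCc1ccccc1
Why: Williamson ether synthesis on an acidic phenol, to which the aldehyde and the aryl bromide are inert.

Step 3
Reactants: 4 orcinol
Product: 5 2-iodo-5-methylbenzene-1,3-diol
Conditions: I2 (1.05 equiv), NaHCO3, THF/H2O, 0 °C to rt
Reagents that add atoms: iodine, [I][I]
Why: Electrophilic aromatic iodination under aqueous bicarbonate, which on resorcinols is known to settle on the position between the two hydroxyls, the methyl group adding further shielding at C4 and C6.

Step 4
Reactants: 5 2-iodo-5-methylbenzene-1,3-diol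
Product: 6 1,3-bis(benzyloxy)-2-iodo-5-methylbenzene
Conditions: BnBr (2.2 equiv), K2CO3, DMF, rt
Reagents that add atoms: benzyl bromide, BrCc1ccccc1
Why: Double Williamson ether synthesis at room temperature, mild enough to keep the aryl iodide in place.

Step 5
Reactants: 6 1,3-bis(benzyloxy)-2-iodo-5-methylbenzene; 3 2-(benzyloxy)-6-bromo-4-methoxybenzaldehyde
Product: 8 [2-(benzyloxy)-6-bromo-4-methoxyphenyl][2,6-bis(benzyloxy)-4-methylphenyl]methanol (racemic), via aryllithium 7 (not isolated)
Conditions: n-BuLi (1.05 equiv), THF, −78 °C; then 3, −78 to −20 °C; then H2O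
Reagents that add atoms: none
Why: Iodine–lithium exchange at −78 °C outruns deprotonation of the benzyl ether CH2 groups, and 1,2-addition of the aryllithium to the aldehyde is far faster than bromine–lithium exchange; the new carbinol centre is racemic and is erased in step 6.

Step 6
Reactants: 8 [2-(benzyloxy)-6-bromo-4-methoxyphenyl][2,6-bis(benzyloxy)-4-methylphenyl]methanol
Product: 9 [2-(benzyloxy)-6-bromo-4-methoxyphenyl][2,6-bis(benzyloxy)-4-methylphenyl]methanone
Conditions: Dess–Martin periodinane (1.5 equiv), CH2Cl2, rt
Reagents that add atoms: none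
Why: Dess–Martin oxidation, a neutral method that is routinely used on crowded benzhydrols and leaves benzyl ethers and the aryl bromide untouched.

Step 7
Reactants: 9 [2-(benzyloxy)-6-bromo-4-methoxyphenyl][2,6-bis(benzyloxy)-4-methylphenyl]methanone
Product: 10 methyl 3-(benzyloxy)-2-[2,6-bis(benzyloxy)-4-methylbenzoyl]-5-methoxybenzoate
Conditions: Pd(OAc)2 (5 mol%), Xantphos (10 mol%), CO (balloon), Et3N, MeOH/DMF, 80 °C
Reagents that add atoms: carbon monoxide, [C-]#[O+]; methanol, CO
Why: Palladium-catalysed alkoxycarbonylation, in which zerovalent palladium inserts into a C–Br bond that has only one ortho neighbour and is activated by the ortho ketone, CO inserts, and methanolysis gives the open methyl ester.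

Step 8
Reactants: 11 2-hydroxy-5-methoxybenzaldehyde
Product: 12 3-bromo-2-hydroxy-5-methoxybenzaldehyde
Conditions: Br2 (1.05 equiv), NaOAc, AcOH, rt
Reagents that add atoms: bromine, BrBr
Why: Electrophilic aromatic bromination directed by the free phenol to C3, its only open ortho position, the para position being blocked by the methoxy group.

Step 9
Reactants: 12 3-bromo-2-hydroxy-5-methoxybenzaldehyde
Product: 13 2,3-dihydroxy-5-methoxybenzaldehyde
Conditions: NaOH (aq), Cu powder (cat.), reflux, N2; then HCl
Reagents that add atoms: sodium hydroxide, [Na+].[OH-]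
Why: Copper-catalysed Ullmann-type hydroxylation of an ortho-bromophenolate, the reaction that converts 5-bromovanillin into 5-hydroxyvanillin, run under nitrogen to protect the catechol.

Step 10
Reactants: 13 2,3-dihydroxy-5-methoxybenzaldehyde
Product: 14 3-(benzyloxy)-2-hydroxy-5-methoxybenzaldehyde
Conditions: NaH (2.1 equiv), DMSO/THF, rt; BnBr (1.0 equiv); then HCl (aq)
Reagents that add atoms: benzyl bromide, BrCc1ccccc1
Why: Regioselective Williamson alkylation of the catechol dianion, in which the O2 phenolate is delocalised into and chelated by the formyl group so that the more basic O3 phenolate takes the single equivalent of benzyl bromide.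

Step 11
Reactants: 15 methyl 2,6-dihydroxy-4-methylbenzoate
Product: 16 methyl 2-(benzyloxy)-6-hydroxy-4-methylbenzoate
Conditions: BnBr (1.0 equiv), K2CO3 (1.1 equiv), acetone, reflux
Reagents that add atoms: benzyl bromide, BrCc1ccccc1
Why: Williamson mono-alkylation of two equivalent phenols, after which the remaining hydroxyl is held in a strong hydrogen bond to the ester carbonyl and reacts more slowly.

Step 12
Reactants: 16 methyl 2-(benzyloxy)-6-hydroxy-4-methylbenzoate
Product: 17 2-(benzyloxy)-6-hydroxy-4-methylbenzoic acid
Conditions: KOH (5 equiv), EtOH/H2O, reflux; then cold HCl (aq)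
Reagents that add atoms: potassium hydroxide, [K+].[OH-]
Why: Saponification of a hindered benzoate under forcing basic conditions that the benzyl ether tolerates, with cold acidification to avoid decarboxylation.

Step 13
Reactants: 17 2-(benzyloxy)-6-hydroxy-4-methylbenzoic acid; 14 3-(benzyloxy)-2-hydroxy-5-methoxybenzaldehyde
Product: 19 2-(benzyloxy)-6-formyl-4-methoxyphenyl 2-(benzyloxy)-6-hydroxy-4-methylbenzoate, via mixed anhydride 18 (not isolated)
Conditions: (CF3CO)2O (1.5 equiv), toluene, 0 °C to rt
Reagents that add atoms: none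
Why: Mixed-anhydride esterification with trifluoroacetic anhydride, the standard depside coupling, which suits di-ortho-substituted electron-rich acids because they react through an acylium-like species and their hydrogen-bonded ortho hydroxyl can stay free.

Step 14
Reactants: 19 2-(benzyloxy)-6-formyl-4-methoxyphenyl 2-(benzyloxy)-6-hydroxy-4-methylbenzoate
Product: 21 methyl 2-(benzyloxy)-6-[2-(benzyloxy)-6-formyl-4-methoxyphenoxy]-4-methylbenzoate, via potassium carboxylate 20 (not isolated)
Conditions: K2CO3 (2.5 equiv), dry DMSO, 80 °C; then MeI, rt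
Reagents that add atoms: iodomethane, CI
Why: Smiles rearrangement (the aryl salicylate to 2-aryloxybenzoate shift known from depsides), in which the ring D phenolate attacks ipso carbon C1' of ring C, activated by the ortho formyl group, through a six-membered spiro Meisenheimer adduct, the carboxylate leaves irreversibly, and O-alkylation with MeI restores the methyl ester.

Step 15
Reactants: 21 methyl 2-(benzyloxy)-6-[2-(benzyloxy)-6-formyl-4-methoxyphenoxy]-4-methylbenzoate
Product: 22 methyl 2-(benzyloxy)-6-[2-(benzyloxy)-6-(hydroxymethyl)-4-methoxyphenoxy]-4-methylbenzoate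
Conditions: NaBH4, THF/MeOH, 0 °C
Reagents that add atoms: none
Why: Chemoselective borohydride reduction of the aldehyde, the hindered ring D ester being inert to NaBH4 at 0 °C.

Step 16
Reactants: 22 methyl 2-(benzyloxy)-6-[2-(benzyloxy)-6-(hydroxymethyl)-4-methoxyphenoxy]-4-methylbenzoate
Product: 23 methyl 2-(benzyloxy)-6-[2-(benzyloxy)-6-(bromomethyl)-4-methoxyphenoxy]-4-methylbenzoate
Conditions: CBr4, PPh3, CH2Cl2, 0 °C
Reagents that add atoms: carbon tetrabromide, BrC(Br)(Br)Br
Why: Appel reaction, a neutral conversion of a primary benzylic alcohol into the bromide that spares the benzyl ethers and the ester.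

Step 17
Reactants: 23 methyl 2-(benzyloxy)-6-[2-(benzyloxy)-6-(bromomethyl)-4-methoxyphenoxy]-4-methylbenzoate
Product: 24 methyl 2-(benzyloxy)-6-{2-(benzyloxy)-6-[(diethoxyphosphoryl)methyl]-4-methoxyphenoxy}-4-methylbenzoate
Conditions: P(OEt)3 (neat), 130 °C
Reagents that add atoms: triethyl phosphite, CCOP(OCC)OCC
Why: Michaelis–Arbuzov reaction of a primary benzylic bromide, driven by loss of volatile bromoethane.

Step 18
Reactants: 24 methyl 2-(benzyloxy)-6-{2-(benzyloxy)-6-[(diethoxyphosphoryl)methyl]-4-methoxyphenoxy}-4-methylbenzoate; 10 methyl 3-(benzyloxy)-2-[2,6-bis(benzyloxy)-4-methylbenzoyl]-5-methoxybenzoate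
Product: 26 pentabenzyl ascomindone B, via keto phosphonate 25 (not isolated)
Conditions: 24 (1.0 equiv) and 10 (1.4 equiv) premixed in THF; LiN(SiMe3)2 (2.3 equiv) added at −78 °C, to 0 °C; then 65 °C; then H2O
Reagents that add atoms: none
Why: LiN(SiMe3)2 removes a benzylic proton of 24, the phosphonate carbanion adds to the ring A ester of 10 and loss of methoxide makes the C1–C2 bond, after which the second equivalent of base stores 25 as its lithium enolate. On heating, C2 of this anion adds to the neighbouring C3 ketone, the oxido phosphonate closes to an oxaphosphetane, and expulsion of lithium diethyl phosphate forms the C2=C3 bond directly at the indenone oxidation level and makes the sequence irreversible. The closest known reactions are the Claisen-type acylation of phosphonate carbanions by esters (the usual entry to keto phosphonates) and the intramolecular Horner–Wadsworth–Emmons closure of cyclopentenones from keto phosphonates that carry a 1,4-related ketone; here both are run in one flask on a more crowded ketone. The five-membered ring closes 5-exo-trig at the ketone, enolendo with respect to the C1 enolate as in every cyclopentenone-forming aldol or olefination, which is workable because the phosphoryl-stabilised carbanion need not stay coplanar with the C1 carbonyl. No stereocentre remains: the two diastereomeric adducts at C2/C3 interconvert by retro-addition and only the one with oxygen and phosphorus cis can eliminate, so both drain to the same planar alkene. The step needs acylation at the ring A ester and not at the ring D ester (seven-membered self-closure) or at the ketone; the ring A ester has a single ortho neighbour whereas the ring D ester sits between two ortho oxygens and the ketone between four ortho substituents, and adding the base to a premixed solution holding excess 10 lets each carbanion meet the external ester as soon as it forms.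

Step 19
Reactants: 26 pentabenzyl ascomindone B
Product: 27 ascomindone B
Conditions: BCl3 (12 equiv), C6HMe5 (15 equiv), CH2Cl2, −78 °C; then H2O
Reagents that add atoms: none
Why: Lewis-acid debenzylation with a cation scavenger, in which BCl3 ionises the five benzyl ethers at −78 °C, pentamethylbenzene captures the benzyl cations by Friedel–Crafts alkylation, and the tetrasubstituted enone, the methyl ester and the two unchelated methyl ethers should survive where hydrogenolysis would endanger the enone.

**Compound list**

1 | 2-bromo-4,6-dimethoxybenzaldehyde | COc1cc(Br)c(C=O)c(OC)c1 | starting material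
2 | 2-bromo-6-hydroxy-4-methoxybenzaldehyde | COc1cc(O)c(C=O)c(Br)c1 | intermediate
3 | 2-(benzyloxy)-6-bromo-4-methoxybenzaldehyde | COc1cc(Br)c(C=O)c(OCc2ccccc2)c1 | intermediate
4 | orcinol (5-methylbenzene-1,3-diol) | Cc1cc(O)cc(O)c1 | starting material
5 | 2-iodo-5-methylbenzene-1,3-diol | Cc1cc(O)c(I)c(O)c1 | intermediate
6 | 1,3-bis(benzyloxy)-2-iodo-5-methylbenzene | Cc1cc(OCc2ccccc2)c(I)c(OCc2ccccc2)c1 | intermediate
7 | [2,6-bis(benzyloxy)-4-methylphenyl]lithium | [Li]c1c(OCc2ccccc2)cc(C)cc1OCc1ccccc1 | intermediate
8 | [2-(benzyloxy)-6-bromo-4-methoxyphenyl][2,6-bis(benzyloxy)-4-methylphenyl]methanol, racemic | COc1cc(Br)c(C(O)c2c(OCc3ccccc3)cc(C)cc2OCc2ccccc2)c(OCc2ccccc2)c1 | intermediate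
9 | [2-(benzyloxy)-6-bromo-4-methoxyphenyl][2,6-bis(benzyloxy)-4-methylphenyl]methanone | COc1cc(Br)c(C(=O)c2c(OCc3ccccc3)cc(C)cc2OCc2ccccc2)c(OCc2ccccc2)c1 | intermediate
10 | methyl 3-(benzyloxy)-2-[2,6-bis(benzyloxy)-4-methylbenzoyl]-5-methoxybenzoate | COC(=O)c1cc(OC)cc(OCc2ccccc2)c1C(=O)c1c(OCc2ccccc2)cc(C)cc1OCc1ccccc1 | intermediate
11 | 2-hydroxy-5-methoxybenzaldehyde | COc1ccc(O)c(C=O)c1 | starting material
12 | 3-bromo-2-hydroxy-5-methoxybenzaldehyde | COc1cc(Br)c(O)c(C=O)c1 | intermediate
13 | 2,3-dihydroxy-5-methoxybenzaldehyde | COc1cc(O)c(O)c(C=O)c1 | intermediate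
14 | 3-(benzyloxy)-2-hydroxy-5-methoxybenzaldehyde | COc1cc(OCc2ccccc2)c(O)c(C=O)c1 | intermediate
15 | methyl 2,6-dihydroxy-4-methylbenzoate | COC(=O)c1c(O)cc(C)cc1O | starting material
16 | methyl 2-(benzyloxy)-6-hydroxy-4-methylbenzoate | COC(=O)c1c(O)cc(C)cc1OCc1ccccc1 | intermediate
17 | 2-(benzyloxy)-6-hydroxy-4-methylbenzoic acid | OC(=O)c1c(O)cc(C)cc1OCc1ccccc1 | intermediate
18 | 2-(benzyloxy)-6-hydroxy-4-methylbenzoic trifluoroacetic anhydride | O=C(OC(=O)C(F)(F)F)c1c(O)cc(C)cc1OCc1ccccc1 | intermediate
19 | 2-(benzyloxy)-6-formyl-4-methoxyphenyl 2-(benzyloxy)-6-hydroxy-4-methylbenzoate (depside) | COc1cc(C=O)c(OC(=O)c2c(O)cc(C)cc2OCc2ccccc2)c(OCc2ccccc2)c1 | intermediate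
20 | potassium 2-(benzyloxy)-6-[2-(benzyloxy)-6-formyl-4-methoxyphenoxy]-4-methylbenzoate | COc1cc(C=O)c(Oc2cc(C)cc(OCc3ccccc3)c2C(=O)[O-])c(OCc2ccccc2)c1.[K+] | intermediate
21 | methyl 2-(benzyloxy)-6-[2-(benzyloxy)-6-formyl-4-methoxyphenoxy]-4-methylbenzoate | COC(=O)c1c(OCc2ccccc2)cc(C)cc1Oc1c(C=O)cc(OC)cc1OCc1ccccc1 | intermediate
22 | methyl 2-(benzyloxy)-6-[2-(benzyloxy)-6-(hydroxymethyl)-4-methoxyphenoxy]-4-methylbenzoate | COC(=O)c1c(OCc2ccccc2)cc(C)cc1Oc1c(CO)cc(OC)cc1OCc1ccccc1 | intermediate
23 | methyl 2-(benzyloxy)-6-[2-(benzyloxy)-6-(bromomethyl)-4-methoxyphenoxy]-4-methylbenzoate | COC(=O)c1c(OCc2ccccc2)cc(C)cc1Oc1c(CBr)cc(OC)cc1OCc1ccccc1 | intermediate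
24 | methyl 2-(benzyloxy)-6-{2-(benzyloxy)-6-[(diethoxyphosphoryl)methyl]-4-methoxyphenoxy}-4-methylbenzoate | CCOP(=O)(OCC)Cc1cc(OC)cc(OCc2ccccc2)c1Oc1cc(C)cc(OCc2ccccc2)c1C(=O)OC | intermediate
25 | keto phosphonate: the ring A aryl ketone of 24, acylated at its benzylic carbon by the ester carbon of 10 (lithium enolate in the flask, drawn in the neutral keto form, C2 configurationally labile) | CCOP(=O)(OCC)C(C(=O)c1cc(OC)cc(OCc2ccccc2)c1C(=O)c1c(OCc2ccccc2)cc(C)cc1OCc1ccccc1)c1cc(OC)cc(OCc2ccccc2)c1Oc1cc(C)cc(OCc2ccccc2)c1C(=O)OC | intermediate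
26 | pentabenzyl ascomindone B | COC(=O)c1c(OCc2ccccc2)cc(C)cc1Oc1c(OCc2ccccc2)cc(OC)cc1C1=C(c2c(OCc3ccccc3)cc(C)cc2OCc2ccccc2)c2c(OCc3ccccc3)cc(OC)cc2C1=O | intermediate
27 | ascomindone B | COC(=O)c1c(O)cc(C)cc1Oc1c(O)cc(OC)cc1C1=C(c2c(O)cc(C)cc2O)c2c(O)cc(OC)cc2C1=O | target

Total step count: 19
Longest linear sequence: 10 steps (8, 9, 10, 13, 14, 15, 16, 17, 18, 19)

**Steps most likely to fail**

**1. Step 18.**
- **What may go wrong:** after the acylation, the fully substituted and doubly stabilised lithium enolate may be too hindered and too weakly nucleophilic to add to the tetra-ortho-substituted ketone, so the sequence stalls before ring closure. The free carbanion may also be lost through seven-membered self-acylation on the ring D ester.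
- **Fallback (sets out from 23 and 9, returns at 26):** Zn dust and LiCl in THF are inserted into bromide 23 to give the benzylic zinc bromide F1, which tolerates the ring D ester. Carbonylative Negishi coupling of F1 with aryl bromide 9 (Pd(OAc)2, Xantphos, CO, THF, 60 °C) makes the C1–C2 bond and gives the phosphorus-free 1,4-diketone F2. Its smaller and more basic ketone enolate (LiN(SiMe3)2, THF, 0 °C) closes by intramolecular aldol addition to the hydroxyindanone F3. Acid dehydration of this tertiary, doubly benzylic alcohol (TsOH, toluene, 80 °C) gives 26.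

**2. Step 14.**
- **What may go wrong:** the para methoxy and ortho benzyloxy groups of ring C raise the barrier to ipso attack, so cleavage of the activated aryl ester by traces of water or carbonate may outrun the aryl migration.
- **Fallback (sets out from 14, returns at 21, making steps 11 to 14 unnecessary):** the ether is made by copper catalysis with the polarity of the rings reversed.
  - Aldehyde 14 is masked with HC(OMe)3 and catalytic TsOH in MeOH as the electron-rich phenol dimethyl acetal F4.
  - Commercial 3-bromo-5-methylphenol is benzylated (BnBr, K2CO3) to the benzyl ether F5. F5 is deprotonated between bromine and oxygen with LiN(iPr)2 in THF at −78 °C to give the aryllithium F6, and quenching with methyl chloroformate gives the ring D bromo ester F7.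
  - Ullmann ether coupling of F4 with F7 (CuI, picolinic acid, K3PO4, DMSO, 90 °C) gives the acetal diaryl ether F8, which dilute aqueous HCl in the work-up converts into 21.

**3. Step 13.**
- **What may go wrong:** acylation of a hydrogen-bonded, di-ortho-substituted phenol by a di-ortho-substituted acid may be slow. This leaves room for self-esterification of 17 through its free hydroxyl and for decarboxylation in the acidic medium.
- **Fallback (sets out from 17, returns at 19):** 17 is closed with acetone, (CF3CO)2O and CF3CO2H to the benzodioxinone F9. Irradiation at 300 nm in CH2Cl2 in the presence of 14 expels acetone and releases the quinoketene F10. This unhindered and highly electrophilic acylating species is captured by the phenol of 14 under neutral conditions to give 19.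

**Further compounds**

F1 | step 18 | {3-(benzyloxy)-2-[3-(benzyloxy)-2-(methoxycarbonyl)-5-methylphenoxy]-5-methoxybenzyl}zinc bromide | COC(=O)c1c(OCc2ccccc2)cc(C)cc1Oc1c(C[Zn]Br)cc(OC)cc1OCc1ccccc1
F2 | step 18 | 1,4-diketone: the ring C benzyl ketone of ring A that still carries the ortho 2,6-bis(benzyloxy)-4-methylbenzoyl group | COC(=O)c1c(OCc2ccccc2)cc(C)cc1Oc1c(CC(=O)c2cc(OC)cc(OCc3ccccc3)c2C(=O)c2c(OCc3ccccc3)cc(C)cc2OCc2ccccc2)cc(OC)cc1OCc1ccccc1
F3 | step 18 | 3-hydroxy-2,3-diarylindan-1-one (aldol adduct, racemic mixture of diastereomers) | COC(=O)c1c(OCc2ccccc2)cc(C)cc1Oc1c(OCc2ccccc2)cc(OC)cc1C1C(=O)c2cc(OC)cc(OCc3ccccc3)c2C1(O)c1c(OCc2ccccc2)cc(C)cc1OCc1ccccc1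
F4 | step 14 | 2-(benzyloxy)-6-(dimethoxymethyl)-4-methoxyphenol | COc1cc(OCc2ccccc2)c(O)c(C(OC)OC)c1
F5 | step 14 | 1-(benzyloxy)-3-bromo-5-methylbenzene | Cc1cc(Br)cc(OCc2ccccc2)c1
F6 | step 14 | [2-(benzyloxy)-6-bromo-4-methylphenyl]lithium | [Li]c1c(Br)cc(C)cc1OCc1ccccc1
F7 | step 14 | methyl 2-(benzyloxy)-6-bromo-4-methylbenzoate | COC(=O)c1c(Br)cc(C)cc1OCc1ccccc1
F8 | step 14 | methyl 2-(benzyloxy)-6-[2-(benzyloxy)-6-(dimethoxymethyl)-4-methoxyphenoxy]-4-methylbenzoate | COC(=O)c1c(OCc2ccccc2)cc(C)cc1Oc1c(C(OC)OC)cc(OC)cc1OCc1ccccc1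
F9 | step 13 | 5-(benzyloxy)-2,2,7-trimethyl-4H-1,3-benzodioxin-4-one | CC1(C)OC(=O)c2c(OCc3ccccc3)cc(C)cc2O1
F10 | step 13 | 5-(benzyloxy)-3-methyl-6-(oxomethylidene)cyclohexa-2,4-dien-1-one (quinoketene) | O=C=C1C(=O)C=C(C)C=C1OCc1ccccc1
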